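**Easy step.** Substrate turns into intermediate on its own, with a half-life of 10 s at 100 °C, and two nucleophiles wait to catch the intermediate.

the same everywhere: first nucleophile 0.950 equiv; second nucleophile 1.30 equiv; protic impurity 0.400 mM; time 15 s
- Sunday's: substrate 2.0 mM; temperature 100 °C; everything together at the start
- Friday's: substrate 2.0 mM; everything together at the start at 80 °C, warmed to 100 °C at 6.0 s
- Tuesday's: substrate 2.0 mM (fed, over 6.0 s); temperature 100 °C; all else is in the flask from the start; the feed brings no volume worth counting
- Wednesday's: substrate 2.0 mM (fed, over 6.0 s); the addition at 80 °C, then warmed to 100 °C; the feed brings no volume worth counting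

1. the best flask by share of target in target plus other capture product; "all alike" if 1.5 percentage points covers them all (Sunday's / Friday's / Tuesday's / Wednesday's / all alike)
2. share of target in target plus other capture product at the end, Sunday's
3. share of target in target plus other capture product at the end, Friday's
4. share of target in target plus other capture product at the end, Tuesday's
5. share of target in target plus other capture product at the end, Wednesday's

- constants are those at 100 °C; use the activation energies for any other temperature

    intermediate → side product (k1 = 0.13 s⁻¹, Ea1 = 83.0 kJ mol⁻¹)
    second nucleophile + intermediate → other capture product (k2 = 12000 M⁻¹ s⁻¹, Ea2 = 40.0 kJ mol⁻¹)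
    first nucleophile + intermediate → target (k3 = 4400 M⁻¹ s⁻¹, Ea3 = 49.0 kJ mol⁻¹)
    second nucleophile → decomposed reagent (k4 = 0.072 s⁻¹, Ea4 = 90.0 kJ mol⁻¹)
    substrate → intermediate (k5 = 0.067 s⁻¹, Ea5 = 100 kJ mol⁻¹)
    first nucleophile + protic impurity → quenched reagent (k6 = 68 M⁻¹ s⁻¹, Ea6 = 46.0 kJ mol⁻¹)
    (constants at 100 °C)

**Odd pair.** At the charge, the intermediate has a half-life of 0.022 s against the second nucleophile and 0.083 s against the first, while the feed in Tuesday's lasts 6.0 s. A species that short-lived should not care how slowly substrate arrives. Yet I expect it to care.

**Capture ratio.** Because capture is much quicker than forming, each intermediate takes its fate from the nucleophiles present as it forms. I call the capture ratio (a selectivity factor) the target made per other capture product at one moment: the first capture constant times c(first nucleophile), over the second capture constant times c(second nucleophile). At the charge and 100 °C it is 0.268, a share of 21.1%. But the second nucleophile also decays by itself, with a half-life of 9.6 s at 100 °C. So I watch this decay, far slower than capture, and not the intermediate's life.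

**Counting turnovers.** I count the decay half-lives passed at the mean moment of forming, and each one counted multiplies the ratio by 2. I hold c(first nucleophile) at its charge and ignore what capture takes from either nucleophile.

In Sunday's, the mean moment of an exponential cut off at 15 s is 6.26 s. That gives a count of 0.651, a ratio of 0.421 and a share of 29.6%.

In Tuesday's, substrate arrives on average at 3.00 s, and the same cut exponential then runs over the remaining 12.0 s. The mean moment is 8.20 s, the count 0.852, the ratio 0.484 and the share 32.6%. I put Tuesday's ahead of Sunday's by 3 percentage points. The flasks started cold need another clock, and I do not count them.

**The forecast.** It names Tuesday's, because slow feeding “delays intermediate formation until the second nucleophile has decayed”. It gives Sunday's 31.7%, Friday's 27.7%, Tuesday's 33.9% and Wednesday's 28.1%. Its Sunday's figure stands above mine, and so does its Tuesday's figure.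

**The result.** The simulation names Tuesday's, with Sunday's 31.7%, Friday's 27.6%, Tuesday's 33.8% and Wednesday's 27.9%, so the forecast holds. Tuesday's share, the highest of the four, belongs to a flask with 45.1% of its substrate unconverted.

**Earlier reading.** Tuesday's recipe stopped at 10 s gets the same reckoning. The window after mean arrival is 7.00 s, so the mean moment is 6.23 s. The count falls to 0.647, and from 0.268 the ratio becomes 0.420, a share of 29.6%. That flask holds 63.0% of its substrate and reads 29.2%.

All constants are invented; the rest is arithmetic.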